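**Retrosynthetic overview**

1. The target comes from allylation at C-6 of a bicyclic vinylogous ester enone; the allyl group enters anti to the angular side chain.
2. The dioxole ring (formed last) comes from methylenation of a 4-hydroxycyclohexane-1,3-dione with BrCH2Cl.
3. The six-membered carbocycle (formed first) comes from an intramolecular aldol addition of a methyl ketone to a non-enolisable α-hydroxy aldehyde, followed by oxidation.
4. Both stereocentres of the open-chain precursor come from Sharpless epoxidation of an E-allylic alcohol and SN2 opening of the epoxide by a benzylic magnesium chloride under CuI catalysis.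
5. Three fragments: A = (2Z)-2-iodobut-2-en-1-ol, B = a ketal-protected 3-oxobutyl zinc iodide (A and B joined by Negishi coupling), C = 3,4,5-trimethoxybenzyl chloride.

Assumption: organometallic and other species that are made and used up in the same flask are counted as non-isolated intermediates of that step, and the aldol product 19 is carried on as a mixture of epimers at its secondary carbinol carbon.

**Route**

Step 1
Reactants: 1 (2E)-but-2-enal (crotonaldehyde)
Product: 2 (2Z)-2-iodobut-2-enal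
Conditions: I2, K2CO3, DMAP (20 mol%), THF/H2O 1:1, 23 °C
Reagents that add atoms: iodine, II
Why: DMAP-mediated α-iodination of the enal (conjugate addition, iodination of the enolate, elimination) gives the thermodynamically preferred Z-α-iodoenal, which fixes the olefin geometry used later.

Step 2
Reactants: 2 (2Z)-2-iodobut-2-enal
Product: 3 (2Z)-2-iodobut-2-en-1-ol
Conditions: NaBH4, CeCl3·7H2O, MeOH, 0 °C
Reagents that add atoms: none
Why: Luche reduction gives clean 1,2-reduction of the enal and leaves the vinyl iodide and its geometry untouched.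

Step 3
Reactants: 4 but-3-en-2-one (methyl vinyl ketone)
Product: 6 2-(2-bromoethyl)-2-methyl-1,3-dioxolane, via 4-bromobutan-2-one 5 (not isolated)
Conditions: HBr (g), CH2Cl2, 0 °C; then HOCH2CH2OH, TsOH (cat.), 4 Å MS, 23 °C
Reagents that add atoms: hydrogen bromide, Br; ethane-1,2-diol, OCCO
Why: Conjugate hydrobromination of the enone followed by acid-catalysed ketalisation masks the ketone before any organometallic chemistry.

Step 4
Reactants: 6 2-(2-bromoethyl)-2-methyl-1,3-dioxolane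
Product: 7 2-(2-iodoethyl)-2-methyl-1,3-dioxolane
Conditions: NaI, NaHCO3, acetone, reflux
Reagents that add atoms: sodium iodide, [Na+].[I-]
Why: Finkelstein halide exchange gives the primary iodide, which inserts zinc under mild conditions.

Step 5
Reactants: 7 2-(2-iodoethyl)-2-methyl-1,3-dioxolane; 3 (2Z)-2-iodobut-2-en-1-ol
Product: 9 (2E)-2-[2-(2-methyl-1,3-dioxolan-2-yl)ethyl]but-2-en-1-ol, via alkylzinc iodide 8 (not isolated)
Conditions: 7, Zn dust (Me3SiCl, BrCH2CH2Br activation), THF, 40 °C; then 3, Pd(OAc)2 (2 mol%), SPhos (4 mol%), THF, 23 °C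
Reagents that add atoms: none
Why: Negishi sp3–sp2 cross-coupling proceeds with retention at the vinyl iodide, so the methyl group ends up trans to CH2OH (E), and the alkylzinc halide tolerates the ketal and, with this catalyst, the free hydroxyl.

Step 6
Reactants: 9 (2E)-2-[2-(2-methyl-1,3-dioxolan-2-yl)ethyl]but-2-en-1-ol
Product: 10 [(2S,3S)-3-methyl-2-[2-(2-methyl-1,3-dioxolan-2-yl)ethyl]oxiran-2-yl]methanol
Conditions: Ti(OiPr)4 (10 mol%), L-(+)-diethyl tartrate (12 mol%), tBuOOH (anhydrous), 4 Å MS, CH2Cl2, −20 °C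
Reagents that add atoms: tert-butyl hydroperoxide, CC(C)(C)OO
Why: Sharpless asymmetric epoxidation with the L-(+)-tartrate ligand delivers oxygen to the face that gives the (2S,3S)-epoxide, which sets the future quaternary carbinol centre, while the E geometry of 9 sets the relative configuration at C-3.

Step 7
Reactants: 11 3,4,5-trihydroxybenzoic acid (gallic acid)
Product: 12 methyl 3,4,5-trimethoxybenzoate
Conditions: Me2SO4, K2CO3, acetone, reflux
Reagents that add atoms: dimethyl sulfate, COS(=O)(=O)OC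
Why: Exhaustive O-methylation (Williamson etherification of the three phenols and esterification of the carboxylate) gives the trimethoxy ester in one operation.

Step 8
Reactants: 12 methyl 3,4,5-trimethoxybenzoate
Product: 13 (3,4,5-trimethoxyphenyl)methanol
Conditions: LiAlH4, THF, 0 → 23 °C
Reagents that add atoms: none
Why: Hydride reduction of the ester gives the benzylic alcohol.

Step 9
Reactants: 13 (3,4,5-trimethoxyphenyl)methanol
Product: 14 5-(chloromethyl)-1,2,3-trimethoxybenzene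
Conditions: SOCl2, DMF (cat.), CH2Cl2, 0 → 23 °C
Reagents that add atoms: thionyl chloride, O=S(Cl)Cl
Why: Deoxychlorination through the chlorosulfite gives the benzylic chloride needed for the magnesium reagent.

Step 10
Reactants: 10 [(2S,3S)-3-methyl-2-[2-(2-methyl-1,3-dioxolan-2-yl)ethyl]oxiran-2-yl]methanol; 14 5-(chloromethyl)-1,2,3-trimethoxybenzene
Product: 16 (2R,3S)-3-methyl-2-[2-(2-methyl-1,3-dioxolan-2-yl)ethyl]-4-(3,4,5-trimethoxyphenyl)butane-1,2-diol, via benzylic magnesium chloride 15 (not isolated)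
Conditions: 14, Mg turnings, THF, 0 °C (slow addition); then 10, CuI (15 mol%), THF, −30 → 0 °C (3 equiv of 15); aq. NH4Cl
Reagents that add atoms: none
Why: CuI-catalysed SN2 opening of the 2,3-epoxy alcohol occurs at C-3 because C-2 is fully substituted, with inversion, which creates the (S)-methyl-bearing stereocentre and leaves the tertiary C–O bond (R in the diol) untouched.

Step 11
Reactants: 16 (2R,3S)-3-methyl-2-[2-(2-methyl-1,3-dioxolan-2-yl)ethyl]-4-(3,4,5-trimethoxyphenyl)butane-1,2-diol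
Product: 17 (2R,3S)-2-hydroxy-3-methyl-2-[2-(2-methyl-1,3-dioxolan-2-yl)ethyl]-4-(3,4,5-trimethoxyphenyl)butanal
Conditions: SO3·pyridine, DMSO, iPr2NEt, CH2Cl2, 0 °C
Reagents that add atoms: none
Why: Parikh–Doering oxidation converts only the primary alcohol to the aldehyde, without glycol cleavage, and the aldehyde cannot epimerise because its α-carbon is quaternary.

Step 12
Reactants: 17 (2R,3S)-2-hydroxy-3-methyl-2-[2-(2-methyl-1,3-dioxolan-2-yl)ethyl]-4-(3,4,5-trimethoxyphenyl)butanal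
Product: 19 (3RS,4R)-3,4-dihydroxy-4-[(2S)-1-(3,4,5-trimethoxyphenyl)propan-2-yl]cyclohexan-1-one, via keto aldehyde 18 (not isolated)
Conditions: TsOH·H2O (20 mol%), THF/H2O 4:1, 40 °C; then DBU (0.5 equiv), 0 °C
Reagents that add atoms: water, O
Why: Ketal hydrolysis followed by base-mediated intramolecular aldol addition (6-enolexo) of the methyl ketone to the non-enolisable aldehyde closes the carbocycle, and the new secondary carbinol centre forms as an epimer mixture that is removed in the next step.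

Step 13
Reactants: 19 (3RS,4R)-3,4-dihydroxy-4-[(2S)-1-(3,4,5-trimethoxyphenyl)propan-2-yl]cyclohexan-1-one
Product: 20 (4R)-4-hydroxy-4-[(2S)-1-(3,4,5-trimethoxyphenyl)propan-2-yl]cyclohexane-1,3-dione
Conditions: 2-iodoxybenzoic acid (IBX), DMSO, 23 °C
Reagents that add atoms: none
Why: IBX oxidises the β-hydroxy ketone to the 1,3-dione without cleaving the vicinal tertiary diol, so both epimers of 19 converge on one compound.

Step 14
Reactants: 20 (4R)-4-hydroxy-4-[(2S)-1-(3,4,5-trimethoxyphenyl)propan-2-yl]cyclohexane-1,3-dione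
Product: 21 (7aR)-7a-[(2S)-1-(3,4,5-trimethoxyphenyl)propan-2-yl]-7,7a-dihydro-1,3-benzodioxol-5(6H)-one
Conditions: BrCH2Cl, Cs2CO3, DMF, 70 °C, high dilution
Reagents that add atoms: bromochloromethane, ClCBr
Why: Double O-alkylation (methylenation) bridges the enol oxygen and the tertiary hydroxyl, and only the enol oxygen next to the carbinol carbon can close a five-membered ring, which fixes the position of the enone.

Step 15
Reactants: 21 (7aR)-7a-[(2S)-1-(3,4,5-trimethoxyphenyl)propan-2-yl]-7,7a-dihydro-1,3-benzodioxol-5(6H)-one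
Product: 23 (6R,7aR)-6-(prop-2-en-1-yl)-7a-[(2S)-1-(3,4,5-trimethoxyphenyl)propan-2-yl]-7,7a-dihydro-1,3-benzodioxol-5(6H)-one, via lithium dienolate 22 (not isolated)
Conditions: LiN(iPr)2 (1.1 equiv), THF, −78 °C; then allyl bromide, −78 → −40 °C
Reagents that add atoms: allyl bromide, C=CCBr
Why: Stork–Danheiser-type α′-alkylation of the vinylogous ester (no γ-hydrogens, since C-7a is quaternary) places the allyl group on the face opposite the pseudo-axial side chain, giving the 6R (trans, equatorial) isomer, which is also the thermodynamically preferred epimer.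

**Compound list**

1 | (2E)-but-2-enal (crotonaldehyde) | C/C=C/C=O | starting material
2 | (2Z)-2-iodobut-2-enal | C/C=C(\I)C=O | intermediate
3 | (2Z)-2-iodobut-2-en-1-ol (fragment A) | C/C=C(\I)CO | intermediate
4 | but-3-en-2-one (methyl vinyl ketone) | CC(=O)C=C | starting material
5 | 4-bromobutan-2-one | CC(=O)CCBr | intermediate
6 | 2-(2-bromoethyl)-2-methyl-1,3-dioxolane | CC1(CCBr)OCCO1 | intermediate
7 | 2-(2-iodoethyl)-2-methyl-1,3-dioxolane (fragment B) | CC1(CCI)OCCO1 | intermediate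
8 | [2-(2-methyl-1,3-dioxolan-2-yl)ethyl]zinc iodide | CC1(CC[Zn]I)OCCO1 | intermediate
9 | (2E)-2-[2-(2-methyl-1,3-dioxolan-2-yl)ethyl]but-2-en-1-ol | C/C=C(/CO)CCC1(C)OCCO1 | intermediate
10 | [(2S,3S)-3-methyl-2-[2-(2-methyl-1,3-dioxolan-2-yl)ethyl]oxiran-2-yl]methanol | OC[C@]1(CCC2(C)OCCO2)O[C@H]1C | intermediate
11 | 3,4,5-trihydroxybenzoic acid (gallic acid) | OC(=O)c1cc(O)c(O)c(O)c1 | starting material
12 | methyl 3,4,5-trimethoxybenzoate | COC(=O)c1cc(OC)c(OC)c(OC)c1 | intermediate
13 | (3,4,5-trimethoxyphenyl)methanol | OCc1cc(OC)c(OC)c(OC)c1 | intermediate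
14 | 5-(chloromethyl)-1,2,3-trimethoxybenzene (fragment C) | ClCc1cc(OC)c(OC)c(OC)c1 | intermediate
15 | (3,4,5-trimethoxybenzyl)magnesium chloride | Cl[Mg]Cc1cc(OC)c(OC)c(OC)c1 | intermediate
16 | (2R,3S)-3-methyl-2-[2-(2-methyl-1,3-dioxolan-2-yl)ethyl]-4-(3,4,5-trimethoxyphenyl)butane-1,2-diol | OC[C@@](O)(CCC1(C)OCCO1)[C@@H](C)Cc2cc(OC)c(OC)c(OC)c2 | intermediate
17 | (2R,3S)-2-hydroxy-3-methyl-2-[2-(2-methyl-1,3-dioxolan-2-yl)ethyl]-4-(3,4,5-trimethoxyphenyl)butanal | O=C[C@@](O)(CCC1(C)OCCO1)[C@@H](C)Cc2cc(OC)c(OC)c(OC)c2 | intermediate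
18 | (2R,3S)-2-hydroxy-3-methyl-2-(3-oxobutyl)-4-(3,4,5-trimethoxyphenyl)butanal | O=C[C@@](O)(CCC(C)=O)[C@@H](C)Cc1cc(OC)c(OC)c(OC)c1 | intermediate
19 | (3RS,4R)-3,4-dihydroxy-4-[(2S)-1-(3,4,5-trimethoxyphenyl)propan-2-yl]cyclohexan-1-one | O=C1CC(O)[C@](O)([C@@H](C)Cc2cc(OC)c(OC)c(OC)c2)CC1 | intermediate
20 | (4R)-4-hydroxy-4-[(2S)-1-(3,4,5-trimethoxyphenyl)propan-2-yl]cyclohexane-1,3-dione | O=C1CC(=O)[C@](O)([C@@H](C)Cc2cc(OC)c(OC)c(OC)c2)CC1 | intermediate
21 | (7aR)-7a-[(2S)-1-(3,4,5-trimethoxyphenyl)propan-2-yl]-7,7a-dihydro-1,3-benzodioxol-5(6H)-one | O=C1C=C2OCO[C@@]2([C@@H](C)Cc3cc(OC)c(OC)c(OC)c3)CC1 | intermediate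
22 | lithium dienolate of 21 | [Li]OC1=CC[C@]2([C@@H](C)Cc3cc(OC)c(OC)c(OC)c3)OCOC2=C1 | intermediate
23 | (6R,7aR)-6-(prop-2-en-1-yl)-7a-[(2S)-1-(3,4,5-trimethoxyphenyl)propan-2-yl]-7,7a-dihydro-1,3-benzodioxol-5(6H)-one | C=CC[C@@H]1C[C@]2([C@@H](C)Cc3cc(OC)c(OC)c(OC)c3)OCOC2=CC1=O | target

**Step count**

Total step count: 15.
Longest linear sequence: 10 steps (1, 2, 5, 6, 10, 11, 12, 13, 14, 15; the chain 3, 4, 5, 6, 10–15 is equally long). Fragment C takes steps 7–9 and joins at step 10.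

**Three steps most likely to fail, with fallbacks**

Step 14 (methylenation of the hydroxy dione). The dione can be alkylated at carbon or at the wrong enol oxygen, and the tertiary hydroxyl is a poor nucleophile. The fallback installs the dioxole carbon beforehand as an acetal on the tertiary oxygen; it sets out from 17 and comes back at 21.
- 17 is protected with chloromethyl methyl ether and iPr2NEt to give (2R,3S)-2-(methoxymethoxy)-3-methyl-2-[2-(2-methyl-1,3-dioxolan-2-yl)ethyl]-4-(3,4,5-trimethoxyphenyl)butanal F8.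
- Mild aqueous TsOH removes the ketal to give (2R,3S)-2-(methoxymethoxy)-3-methyl-2-(3-oxobutyl)-4-(3,4,5-trimethoxyphenyl)butanal F9 in the flask.
- DBU closes F9 by the same intramolecular aldol to (3RS,4R)-3-hydroxy-4-(methoxymethoxy)-4-[(2S)-1-(3,4,5-trimethoxyphenyl)propan-2-yl]cyclohexan-1-one F10.
- IBX gives (4R)-4-(methoxymethoxy)-4-[(2S)-1-(3,4,5-trimethoxyphenyl)propan-2-yl]cyclohexane-1,3-dione F11.
- BF3·OEt2 in CH2Cl2 ionises the acetal, and the neighbouring enol oxygen traps the oxocarbenium ion with loss of methanol, giving 21.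

Step 10 (opening of the epoxide by the benzylic magnesium reagent). Wurtz coupling of 14, chloride attack at the tertiary carbon and slow reaction next to the quaternary centre are all possible. The fallback exchanges the two carbon groups so that methyl is the nucleophile; it sets out from 6 and 14 and comes back at 16.
- 6 and Mg give [2-(2-methyl-1,3-dioxolan-2-yl)ethyl]magnesium bromide F1.
- F1 adds anti across the magnesium alkoxide of prop-2-yn-1-ol (made with MeMgCl) under CuI catalysis, and I2 quench gives (2Z)-3-iodo-2-[2-(2-methyl-1,3-dioxolan-2-yl)ethyl]prop-2-en-1-ol F2.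
- 14 with Zn dust and LiCl gives (3,4,5-trimethoxybenzyl)zinc chloride F3.
- Negishi coupling of F3 with F2 (Pd(PPh3)4) gives (2Z)-2-[2-(2-methyl-1,3-dioxolan-2-yl)ethyl]-4-(3,4,5-trimethoxyphenyl)but-2-en-1-ol F4.
- Sharpless epoxidation with L-(+)-diethyl tartrate gives [(2S,3R)-2-[2-(2-methyl-1,3-dioxolan-2-yl)ethyl]-3-(3,4,5-trimethoxybenzyl)oxiran-2-yl]methanol F5.
- Me2CuLi opens F5 at C-3 with inversion to give 16.

Step 12 (aldol addition without dehydration). The adduct may lose water, or the α-hydroxy aldehyde may rearrange under base. The fallback accepts the dehydration and puts the second oxygen in afterwards; it sets out from 17 and comes back at 20, so it also replaces step 13.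
- 17 is heated with TsOH in THF/H2O so that ketal hydrolysis, intramolecular aldol condensation and dehydration give (4R)-4-hydroxy-4-[(2S)-1-(3,4,5-trimethoxyphenyl)propan-2-yl]cyclohex-2-en-1-one F6.
- H2O2 and NaOH in MeOH epoxidise the enone to (5R)-5-hydroxy-5-[(2S)-1-(3,4,5-trimethoxyphenyl)propan-2-yl]-7-oxabicyclo[4.1.0]heptan-2-one F7.
- Pd(PPh3)4 with 1,2-bis(diphenylphosphino)ethane in toluene at 80 °C isomerises the α,β-epoxy ketone F7 to the 1,3-dione 20.

Further compounds

F1 | step 10 | [2-(2-methyl-1,3-dioxolan-2-yl)ethyl]magnesium bromide | CC1(CC[Mg]Br)OCCO1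
F2 | step 10 | (2Z)-3-iodo-2-[2-(2-methyl-1,3-dioxolan-2-yl)ethyl]prop-2-en-1-ol | OC/C(CCC1(C)OCCO1)=C\I
F3 | step 10 | (3,4,5-trimethoxybenzyl)zinc chloride | Cl[Zn]Cc1cc(OC)c(OC)c(OC)c1
F4 | step 10 | (2Z)-2-[2-(2-methyl-1,3-dioxolan-2-yl)ethyl]-4-(3,4,5-trimethoxyphenyl)but-2-en-1-ol | OC/C(CCC1(C)OCCO1)=C\Cc2cc(OC)c(OC)c(OC)c2
F5 | step 10 | [(2S,3R)-2-[2-(2-methyl-1,3-dioxolan-2-yl)ethyl]-3-(3,4,5-trimethoxybenzyl)oxiran-2-yl]methanol | OC[C@]1(CCC2(C)OCCO2)O[C@@H]1Cc3cc(OC)c(OC)c(OC)c3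
F6 | step 12 | (4R)-4-hydroxy-4-[(2S)-1-(3,4,5-trimethoxyphenyl)propan-2-yl]cyclohex-2-en-1-one | O=C1C=C[C@](O)([C@@H](C)Cc2cc(OC)c(OC)c(OC)c2)CC1
F7 | step 12 | (5R)-5-hydroxy-5-[(2S)-1-(3,4,5-trimethoxyphenyl)propan-2-yl]-7-oxabicyclo[4.1.0]heptan-2-one | O=C1C2OC2[C@](O)([C@@H](C)Cc3cc(OC)c(OC)c(OC)c3)CC1
F8 | step 14 | (2R,3S)-2-(methoxymethoxy)-3-methyl-2-[2-(2-methyl-1,3-dioxolan-2-yl)ethyl]-4-(3,4,5-trimethoxyphenyl)butanal | O=C[C@@](OCOC)(CCC1(C)OCCO1)[C@@H](C)Cc2cc(OC)c(OC)c(OC)c2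
F9 | step 14 | (2R,3S)-2-(methoxymethoxy)-3-methyl-2-(3-oxobutyl)-4-(3,4,5-trimethoxyphenyl)butanal | O=C[C@@](OCOC)(CCC(C)=O)[C@@H](C)Cc1cc(OC)c(OC)c(OC)c1
F10 | step 14 | (3RS,4R)-3-hydroxy-4-(methoxymethoxy)-4-[(2S)-1-(3,4,5-trimethoxyphenyl)propan-2-yl]cyclohexan-1-one | O=C1CC(O)[C@](OCOC)([C@@H](C)Cc2cc(OC)c(OC)c(OC)c2)CC1
F11 | step 14 | (4R)-4-(methoxymethoxy)-4-[(2S)-1-(3,4,5-trimethoxyphenyl)propan-2-yl]cyclohexane-1,3-dione | O=C1CC(=O)[C@](OCOC)([C@@H](C)Cc2cc(OC)c(OC)c(OC)c2)CC1
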